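**Assumption:** the two sulfate half-esters are written in the free-acid form of the target. In practice 21 and 22 would be handled as triethylammonium salts, and the acid form is reached by a cold pass through a sulfonic acid cation-exchange resin.

## The problem

Isorhamnetin 3,7-di-O-sulfate is a flavonol. Ring A (benzo) is fused to the 4-pyranone ring C through C4a and C8a, and ring B, a guaiacyl group, is attached at C2. There is no stereocentre, so nothing has to be set or relayed. The difficulty lies in the five oxygens: O3 and O7 carry sulfate half-esters, O3' is a methyl ether, and O5 and O4' are free phenols. Aryl and enol sulfate monoesters are ionic, solvolyse in acid and are awkward to purify on silica, so they must be installed late and the last deprotection must be neutral. O4' has to be masked during sulfation, whereas O5 is held in a hydrogen bond to the C4 carbonyl and is the least reactive hydroxyl of the molecule. The enabling feature is ring C itself: a 3-oxygenated 4-pyranone that carries a carbon substituent at C8a is the skeleton of comenic acid. The carboxyl carbon of that acid can become C5 (its carbonyl oxygen becoming O5), and the C8a=C4a double bond of the pyranone can act as the vinyl unit of a vinylketene. The phloroglucinol ring A (C5 to C8) can therefore be annulated last, with O5 arriving as a free chelated phenol and O7 as an ether that is removed on demand.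

## Retrosynthesis

**Sulfate and benzyl removal (22 from 21 from 20).** The O4'–benzyl bond and the two O–S bonds are cut first. Taking the sulfates off last-but-one keeps every earlier intermediate neutral and chromatographable. The benzyl ether is chosen for O4' because hydrogenolysis is neutral and aryl sulfate salts survive it. The forward sulfation of triol 20 must esterify the enol O3 and the phenol O7 and leave the chelated O5 alone.

**Acid unmasking (20 from 19).** The O7–tert-butyl and O3–methoxymethyl bonds are cut together. Both are cleaved by acid under conditions an aryl benzyl ether tolerates, so one operation exposes exactly the two oxygens that are to be sulfated. O5 is distinguished from O7 by chelation, so a partial loss of the tert-butyl group earlier would not harm the route.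

**Ring A benzannulation (19 from 9 and 14).** Four bonds are cut: C8–C8a, C5–C6, C7–C8 and C4a–C5. This removes ring A entirely and leaves the pyranonyl diazo ketone 9 and tert-butoxyacetylene 14. The neighbouring disconnections through ring C start from a phloroglucinol-type ring A and then have to create or repair ring C. Here ring C is present from the first step at the correct oxidation level. Precursor 9 is a monocyclic heterocycle with one aryl group; 14 is a two-carbon unit. The forward reaction must generate ketene 15 by Wolff rearrangement, combine it with 14 in the right orientation, and carry cyclobutenone 16 through ring opening and 6π closure onto C4a, all with light that only the diazo ketone absorbs.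

**Diazo ketone (9 from 7 from 6).** The bond between the carbonyl carbon and the diazo carbon is cut, which means acylation of diazomethane by an activated form of acid 7. The mixed carbonic anhydride 8 is preferred to an acid chloride because no hydrogen chloride is released next to the methoxymethyl acetal. Acid 7 comes from methyl ester 6 by saponification.

**Ring B attachment (6 from 4 and 5).** The C2–C1' bond of the flavone (C6–aryl of the pyranone) is cut as a Suzuki–Miyaura coupling of bromopyranone 4 with boronic acid 5. Building the pyranone around the aryl group would give up the advantage that comenic acid already supplies ring C with O3 and the future C5 carbon in place.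

**Pyranone functionalisation (4 from 3 from 2 from 1).** Only functional-group operations remain: the O–methoxymethyl bond, the C6–Br bond (placed ortho to the free enol hydroxyl, the position that 3-hydroxy-4-pyranones offer to electrophiles) and the methyl ester of comenic acid 1.

**Alkyne (14 from 12 from 10).** The triple bond is traced to dichlorovinyl ether 12 by double dehalogenation. The C–O bond is traced to addition of tert-butoxide to dichloroacetylene 11, which is formed in the flask from trichloroethylene 10.

## Roads not taken

**Alternative 1:** aryne insertion into an α-alkoxycinnamic acid.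
- Cut: O1–C8a, C4–C4a and O1–C2.
- Forward: fluoride releases the 3,5-dioxygenated aryne from silyl triflate A1. The carboxylate of acid A2 adds at C8a, the aryl anion takes the acyl carbon, and the freed phenoxide closes ring C by conjugate addition, giving racemic trans-flavanone A3.
- Merits: the step is convergent, and the regiochemistry is right because a nucleophile attacks the aryne carbon remote from the flanking alkoxy group. It needs neither light nor diazomethane.
- Weak points: A3 is at the flavanone oxidation level, so two stereocentres are made only to be erased by a later dehydrogenation of a 3-alkoxyflavanone bearing electron-rich rings. The oxa-Michael closure onto an α-alkoxy, β-(electron-rich aryl) enone is slow and reversible. A1 itself costs several steps.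
- Comparison: the three identical acetals on A3 would not be a handicap, since chelation differentiates O5 in any case. The overall count would be no shorter than the chosen route. The chosen plan sets against the operational simplicity of Alternative 1 the fact that ring C never leaves the flavonol oxidation level.

**Alternative 2:** enolate aroylation, then fluoride displacement.
- Cut: C2–C3 and O1–C8a.
- Forward: the lithium enolate of trifluorophenyl ketone A4 is C-acylated by acid chloride A5, and the diketone enolate oxygen displaces an ortho fluoride to give difluoroflavone A6.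
- Merits: this is robust, scalable chemistry with no regiochemical question in the ring closure, and as a ring-forming step it is more reliable than the benzannulation proposed here.
- Weak points: A6 has fluorine where O5 and O7 must be. Two further C–F to C–O substitutions are needed on a late intermediate; the second is slowed by the donor introduced in the first, and the oxygen nucleophiles must bring groups orthogonal to the 4'-benzyl ether.
- Comparison: the chosen plan sets against the robustness of Alternative 2 the fact that every ring A oxygen arrives with its carbon, so no forcing substitution follows ring formation.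

**Alternative 3:** thermal condensation of free phloroglucinol with a keto ester.
- Cut: C4–C4a and O1–C2.
- Forward: heating phloroglucinol A7 with 2-benzoyloxy-3-oxo ester A8 without solvent gives 3-benzoyloxyflavone A9.
- Merits: this is clearly the shortest road. A7 is symmetric, so there is no regiochemistry to control; ring A needs no protection; and mild removal of the benzoate from A9 gives triol 20 of the present route in roughly half the number of steps.
- Weak points: the melt runs far above 200 °C. A8 can transfer its benzoyl group to the phloroglucinol hydroxyls or fragment, attack at the ketone carbonyl leads towards coumarins instead of chromones, and the benzyl ether is exposed to a phenolic melt.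
- Comparison: on step economy Alternative 3 is better. The chosen plan sets against it a ring construction at room temperature and 80 °C through a single mechanistic channel, and intermediates that remain neutral and easy to purify.

Key step: step 9

## Route

Step 1
Reactants: 1 comenic acid (5-hydroxy-4-oxo-4H-pyran-2-carboxylic acid)
Product: 2 methyl 5-hydroxy-4-oxo-4H-pyran-2-carboxylate
Conditions: MeOH, H2SO4 (cat.), reflux
Reagents that add atoms: methanol, CO
Why: Fischer esterification; the enolic 5-hydroxyl and the pyranone are inert to acidic methanol.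

Step 2
Reactants: 2 methyl 5-hydroxy-4-oxo-4H-pyran-2-carboxylate
Product: 3 methyl 6-bromo-5-hydroxy-4-oxo-4H-pyran-2-carboxylate
Conditions: NBS, MeCN, 0 °C to rt
Reagents that add atoms: N-bromosuccinimide, O=C1CCC(=O)N1Br
Why: Electrophilic bromination of a 3-hydroxy-4-pyranone goes to the free position ortho to the enol hydroxyl (C6), the same site that comenic and kojic acid offer to bromine and to Mannich electrophiles.

Step 3
Reactants: 3 methyl 6-bromo-5-hydroxy-4-oxo-4H-pyran-2-carboxylate
Product: 4 methyl 6-bromo-5-(methoxymethoxy)-4-oxo-4H-pyran-2-carboxylate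
Conditions: MOMCl, i-Pr2NEt, CH2Cl2, 0 °C to rt
Reagents that add atoms: chloromethyl methyl ether, COCCl
Why: O-alkylation of the acidic enol hydroxyl; the acetal masks O3 through the basic, organometallic and photochemical steps and is removed later by acid.

Step 4
Reactants: 4 methyl 6-bromo-5-(methoxymethoxy)-4-oxo-4H-pyran-2-carboxylate; 5 4-benzyloxy-3-methoxyphenylboronic acid
Product: 6 methyl 6-(4-benzyloxy-3-methoxyphenyl)-5-(methoxymethoxy)-4-oxo-4H-pyran-2-carboxylate
Conditions: Pd(dppf)Cl2 (5 mol %), K3PO4, PhMe/H2O, 80 °C
Reagents that add atoms: none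
Why: Suzuki–Miyaura coupling; the C6–Br bond is a vinylogous acyl bromide and adds readily to zerovalent palladium, and the biphasic phosphate medium keeps the ester and the pyranone away from strong aqueous base.

Step 5
Reactants: 6 methyl 6-(4-benzyloxy-3-methoxyphenyl)-5-(methoxymethoxy)-4-oxo-4H-pyran-2-carboxylate
Product: 7 6-(4-benzyloxy-3-methoxyphenyl)-5-(methoxymethoxy)-4-oxo-4H-pyran-2-carboxylic acid
Conditions: LiOH (1.1 equiv), THF/H2O, 0 °C; then 1 M HCl to pH 2, 0 °C
Reagents that add atoms: lithium hydroxide, [Li+].[OH-]
Why: Saponification of an activated heteroaryl ester; one equivalent of hydroxide at 0 °C avoids ring opening of the pyranone, and the brief cold acidification spares the acetal.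

Step 6
Reactants: 7 6-(4-benzyloxy-3-methoxyphenyl)-5-(methoxymethoxy)-4-oxo-4H-pyran-2-carboxylic acid
Product: 9 2-diazo-1-[6-(4-benzyloxy-3-methoxyphenyl)-5-(methoxymethoxy)-4-oxo-4H-pyran-2-yl]ethanone, via mixed isobutyl carbonic anhydride 8 (not isolated)
Conditions: i-BuOCOCl, N-methylmorpholine, THF, −15 °C; then CH2N2, Et2O, −15 °C to rt
Reagents that add atoms: diazomethane, C=[N+]=[N-]
Why: Acylation of diazomethane by a mixed anhydride (first stage of the Arndt–Eistert sequence); the departing carbonate takes up the proton, so no hydrogen chloride is formed and the acetal and the diazo ketone both survive.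

Step 7
Reactants: 10 trichloroethylene
Product: 12 (E)-1-tert-butoxy-1,2-dichloroethene, via dichloroacetylene 11 (not isolated)
Conditions: KOtBu, THF, −50 °C to rt
Reagents that add atoms: potassium tert-butoxide, CC(C)(C)[O-].[K+]
Why: Base-induced elimination gives dichloroacetylene in the flask, and anti addition of tert-butanol across it under alkoxide catalysis gives the E dichloroenol ether; the hazardous alkyne is consumed as it forms.

Step 8
Reactants: 12 (E)-1-tert-butoxy-1,2-dichloroethene
Product: 14 tert-butoxyacetylene, via lithium tert-butoxyacetylide 13 (not isolated)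
Conditions: n-BuLi (2.1 equiv), Et2O, −78 to −40 °C; then H2O, −78 to 0 °C; distil at reduced pressure, store cold
Reagents that add atoms: none
Why: Dehydrochlorination followed by chlorine–lithium exchange gives the lithium acetylide, and protonation gives the volatile ynol ether, which is kept cold because it loses isobutene on warming.

Step 9
Reactants: 9 2-diazo-1-[6-(4-benzyloxy-3-methoxyphenyl)-5-(methoxymethoxy)-4-oxo-4H-pyran-2-yl]ethanone; 14 tert-butoxyacetylene
Product: 19 2-(4-benzyloxy-3-methoxyphenyl)-7-tert-butoxy-5-hydroxy-3-(methoxymethoxy)-4H-chromen-4-one, via pyranonylketene 15 (not isolated), via 3-tert-butoxy-4-pyranonylcyclobutenone 16 (not isolated), via dienylketene 17 (not isolated), via 4aH-chromene-4,5-dione 18 (not isolated)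
Conditions: 14 (3 equiv), ClCH2CH2Cl, hν (blue LEDs, 440–450 nm), 15–20 °C; then remove excess 14 in vacuo, PhMe, 80 °C
Reagents that add atoms: none
Why: Excitation of the long-wavelength band of the diazo ketone expels N2 with 1,2-shift of the pyranone carbon (Wolff rearrangement), giving ketene 15 and the C8–C8a bond. The nucleophilic terminal carbon of ynol ether 14 attacks the ketene carbonyl carbon and a [2+2] cycloaddition gives 3-alkoxycyclobutenone 16 (C5–C6 and C7–C8). Reversible thermal 4π ring opening gives dienylketene 17; the isomer with the ketene cis to the pyranone closes ring A by 6π electrocyclisation onto C4a (C4a–C5), and dienone 18 tautomerises to the chelated phenol 19. The closest known reaction type is the second-generation Danheiser benzannulation of aryl, heteroaryl and alkenyl diazo ketones with alkoxy- and siloxyalkynes; here the C8a=C4a bond of a 4-pyranone serves as the vinyl unit, a substrate not yet used in this reaction. No stereocentre is retained: the sp3 carbons of 16 and 18 are racemic and are erased by ring opening and enolisation. The selectivity required is regiochemical, with the alkoxy carbon meta to the new hydroxyl (O7 and O5), and the polarisation of the ynol ether secures it. Chemoselectivity rests on the wavelength: the 3-alkoxy-2-arylpyranone and the flavone product absorb below about 400 nm and are not excited, which avoids hydrogen abstraction from the O3 acetal by an excited carbonyl.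

Step 10
Reactants: 19 2-(4-benzyloxy-3-methoxyphenyl)-7-tert-butoxy-5-hydroxy-3-(methoxymethoxy)-4H-chromen-4-one
Product: 20 2-(4-benzyloxy-3-methoxyphenyl)-3,5,7-trihydroxy-4H-chromen-4-one
Conditions: CF3CO2H, CH2Cl2, H2O (5 equiv), 0 °C to rt
Reagents that add atoms: none
Why: Acidolysis of the aryl tert-butyl ether and hydrolysis of the methoxymethyl acetal; water traps the cations so that the electron-rich ring A is not alkylated, and the aryl benzyl ether is stable to dilute trifluoroacetic acid at this temperature.

Step 11
Reactants: 20 2-(4-benzyloxy-3-methoxyphenyl)-3,5,7-trihydroxy-4H-chromen-4-one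
Product: 21 2-(4-benzyloxy-3-methoxyphenyl)-5-hydroxy-4-oxo-4H-chromene-3,7-diyl bis(hydrogen sulfate)
Conditions: SO3·NEt3 (8 equiv), N,N-dimethylacetamide, 65 °C; isolated as the bis(triethylammonium) salt on reversed-phase silica
Reagents that add atoms: sulfur trioxide–triethylamine complex, CC[N+](CC)(CC)S(=O)(=O)[O-]
Why: O-sulfation with an amine–sulfur trioxide complex; the acidic 7-hydroxyl and the enolic 3-hydroxyl react, whereas the 5-hydroxyl, locked in a hydrogen bond to the C4 carbonyl, is known to resist these conditions in flavonoids.

Step 12
Reactants: 21 2-(4-benzyloxy-3-methoxyphenyl)-5-hydroxy-4-oxo-4H-chromene-3,7-diyl bis(hydrogen sulfate)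
Product: 22 isorhamnetin 3,7-di-O-sulfate
Conditions: H2 (1 atm), Pd/C (10 %), MeOH, rt; then sulfonic acid cation-exchange resin (acid form), H2O, 0 °C, lyophilise
Reagents that add atoms: none
Why: Hydrogenolysis of the aryl benzyl ether under neutral conditions; sulfate monoester salts and the flavonol C2=C3 bond are not reduced, so O4' is freed last without touching the sulfates.

## Compound list

1 | comenic acid (5-hydroxy-4-oxo-4H-pyran-2-carboxylic acid) | O=C(O)c1cc(=O)c(O)co1 | starting material
2 | methyl 5-hydroxy-4-oxo-4H-pyran-2-carboxylate | COC(=O)c1cc(=O)c(O)co1 | intermediate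
3 | methyl 6-bromo-5-hydroxy-4-oxo-4H-pyran-2-carboxylate | COC(=O)c1cc(=O)c(O)c(Br)o1 | intermediate
4 | methyl 6-bromo-5-(methoxymethoxy)-4-oxo-4H-pyran-2-carboxylate | COCOc1c(Br)oc(C(=O)OC)cc1=O | intermediate
5 | 4-benzyloxy-3-methoxyphenylboronic acid | COc1cc(B(O)O)ccc1OCc1ccccc1 | starting material
6 | methyl 6-(4-benzyloxy-3-methoxyphenyl)-5-(methoxymethoxy)-4-oxo-4H-pyran-2-carboxylate | COCOc1c(-c2ccc(OCc3ccccc3)c(OC)c2)oc(C(=O)OC)cc1=O | intermediate
7 | 6-(4-benzyloxy-3-methoxyphenyl)-5-(methoxymethoxy)-4-oxo-4H-pyran-2-carboxylic acid | COCOc1c(-c2ccc(OCc3ccccc3)c(OC)c2)oc(C(=O)O)cc1=O | intermediate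
8 | mixed isobutyl carbonic anhydride of acid 7 (not isolated) | COCOc1c(-c2ccc(OCc3ccccc3)c(OC)c2)oc(C(=O)OC(=O)OCC(C)C)cc1=O | intermediate
9 | 2-diazo-1-[6-(4-benzyloxy-3-methoxyphenyl)-5-(methoxymethoxy)-4-oxo-4H-pyran-2-yl]ethanone | [N-]=[N+]=CC(=O)c1cc(=O)c(OCOC)c(-c2ccc(OCc3ccccc3)c(OC)c2)o1 | intermediate
10 | trichloroethylene | ClC=C(Cl)Cl | starting material
11 | dichloroacetylene (not isolated) | ClC#CCl | intermediate
12 | (E)-1-tert-butoxy-1,2-dichloroethene | Cl/C=C(/Cl)OC(C)(C)C | intermediate
13 | lithium tert-butoxyacetylide (not isolated) | [Li]C#COC(C)(C)C | intermediate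
14 | tert-butoxyacetylene | C#COC(C)(C)C | intermediate
15 | [6-(4-benzyloxy-3-methoxyphenyl)-5-(methoxymethoxy)-4-oxo-4H-pyran-2-yl]ketene (not isolated) | O=C=Cc1cc(=O)c(OCOC)c(-c2ccc(OCc3ccccc3)c(OC)c2)o1 | intermediate
16 | racemic 3-tert-butoxy-4-[6-(4-benzyloxy-3-methoxyphenyl)-5-(methoxymethoxy)-4-oxo-4H-pyran-2-yl]cyclobut-2-en-1-one (not isolated) | O=C1C=C(OC(C)(C)C)C1c1cc(=O)c(OCOC)c(-c2ccc(OCc3ccccc3)c(OC)c2)o1 | intermediate
17 | (3E)-3-tert-butoxy-4-[6-(4-benzyloxy-3-methoxyphenyl)-5-(methoxymethoxy)-4-oxo-4H-pyran-2-yl]buta-1,3-dien-1-one, ketene chain cis to the pyranone (not isolated) | O=C=C/C(OC(C)(C)C)=C\c1cc(=O)c(OCOC)c(-c2ccc(OCc3ccccc3)c(OC)c2)o1 | intermediate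
18 | racemic 2-(4-benzyloxy-3-methoxyphenyl)-7-tert-butoxy-3-(methoxymethoxy)-4aH-chromene-4,5-dione (not isolated) | O=C1C=C(OC(C)(C)C)C=C2OC(c3ccc(OCc4ccccc4)c(OC)c3)=C(OCOC)C(=O)C12 | intermediate
19 | 2-(4-benzyloxy-3-methoxyphenyl)-7-tert-butoxy-5-hydroxy-3-(methoxymethoxy)-4H-chromen-4-one | COCOc1c(-c2ccc(OCc3ccccc3)c(OC)c2)oc2cc(OC(C)(C)C)cc(O)c2c1=O | intermediate
20 | 2-(4-benzyloxy-3-methoxyphenyl)-3,5,7-trihydroxy-4H-chromen-4-one | COc1cc(-c2oc3cc(O)cc(O)c3c(=O)c2O)ccc1OCc1ccccc1 | intermediate
21 | 2-(4-benzyloxy-3-methoxyphenyl)-5-hydroxy-4-oxo-4H-chromene-3,7-diyl bis(hydrogen sulfate) | COc1cc(-c2oc3cc(OS(=O)(=O)O)cc(O)c3c(=O)c2OS(=O)(=O)O)ccc1OCc1ccccc1 | intermediate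
22 | isorhamnetin 3,7-di-O-sulfate | COc1cc(-c2oc3cc(OS(=O)(=O)O)cc(O)c3c(=O)c2OS(=O)(=O)O)ccc1O | target

## Step count and risks

Total: 12 steps. Longest linear sequence: 10 steps (steps 1 to 6 and 9 to 12, from 1 to 22); the alkyne branch (steps 7 and 8) joins at step 9.

**Step 9 (key step).**
- What may go wrong: the diazo band at 440–450 nm is weak, so irradiation may be slow, and in that time the ketene can be consumed by dimerisation or by acylating the phenolic product. The cascade may also stall at the cyclobutenone if ring opening needs more heat than the tert-butyl enol ether tolerates without losing isobutene. The 4-pyranone double bond has not yet served as the vinyl unit in this benzannulation.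
- Fallback without light: from 9, silver benzoate (PhCO2Ag) and Et3N in THF/H2O effect Arndt–Eistert homologation to [6-(4-benzyloxy-3-methoxyphenyl)-5-(methoxymethoxy)-4-oxo-4H-pyran-2-yl]acetic acid F1. This is converted with 1-chloro-N,N,2-trimethylprop-1-en-1-amine into the acid chloride F2 under neutral conditions. Dehydrochlorination of F2 with Et3N in CH2Cl2 at 0 °C in the presence of 14 generates ketene 15 and gives cyclobutenone 16, now isolated. Heating 16 in toluene returns to the route at 19.

**Step 6.**
- What may go wrong: diazomethane may add as a dipole across the electron-poor C2=C3 bond of the pyranone, or attack the carbonate carbonyl of the mixed anhydride and regenerate an ester.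
- Fallback by diazo transfer: from 6, Me(MeO)NH·HCl and i-PrMgCl (THF, −20 °C) give the N-methoxy-N-methylamide F3. MeMgBr at −78 °C gives 2-acetyl-6-(4-benzyloxy-3-methoxyphenyl)-5-(methoxymethoxy)-4H-pyran-4-one F4. LiN(SiMe3)2 and CF3CO2CH2CF3 give the trifluoroacetyl ketone F5. Detrifluoroacetylative diazo transfer with MsN3, Et3N and H2O in MeCN returns to the route at 9.

**Step 4.**
- What may go wrong: aqueous base may displace the bromide by addition–elimination at C6 or open the pyranone before transmetalation occurs, and the electron-rich boronic acid may protodeboronate.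
- Fallback by base-free Stille coupling: 4-benzyloxy-1-bromo-3-methoxybenzene F6 is converted (n-BuLi, then Bu3SnCl) into tributyl(4-benzyloxy-3-methoxyphenyl)stannane F7. F7 is coupled with 4 using Pd(PPh3)4 and CuI in DMF at 60 °C, returning to the route at 6.

**Step 11.**
- What may go wrong: esterification of the hydrogen-bonded enol O3 may stay incomplete, forcing may begin to sulfate O5, and the resulting ionic mixture is hard to separate.
- Fallback with protected sulfates: from 20, 2,2,2-trichloroethyl chlorosulfate with Et3N and DMAP in THF gives the neutral, chromatographable bis(2,2,2-trichloroethyl sulfate) F8. Transfer hydrogenolysis (Pd/C, HCO2NH4, MeOH) removes both trichloroethyl groups and the benzyl ether in one operation and returns to the route at 22 after cation exchange.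

## Further compounds

F1 | step 9 | [6-(4-benzyloxy-3-methoxyphenyl)-5-(methoxymethoxy)-4-oxo-4H-pyran-2-yl]acetic acid | COCOc1c(-c2ccc(OCc3ccccc3)c(OC)c2)oc(CC(=O)O)cc1=O
F2 | step 9 | [6-(4-benzyloxy-3-methoxyphenyl)-5-(methoxymethoxy)-4-oxo-4H-pyran-2-yl]acetyl chloride | COCOc1c(-c2ccc(OCc3ccccc3)c(OC)c2)oc(CC(=O)Cl)cc1=O
F3 | step 6 | 6-(4-benzyloxy-3-methoxyphenyl)-N-methoxy-5-(methoxymethoxy)-N-methyl-4-oxo-4H-pyran-2-carboxamide | COCOc1c(-c2ccc(OCc3ccccc3)c(OC)c2)oc(C(=O)N(C)OC)cc1=O
F4 | step 6 | 2-acetyl-6-(4-benzyloxy-3-methoxyphenyl)-5-(methoxymethoxy)-4H-pyran-4-one | COCOc1c(-c2ccc(OCc3ccccc3)c(OC)c2)oc(C(C)=O)cc1=O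
F5 | step 6 | 1-[6-(4-benzyloxy-3-methoxyphenyl)-5-(methoxymethoxy)-4-oxo-4H-pyran-2-yl]-4,4,4-trifluorobutane-1,3-dione | COCOc1c(-c2ccc(OCc3ccccc3)c(OC)c2)oc(C(=O)CC(=O)C(F)(F)F)cc1=O
F6 | step 4 | 4-benzyloxy-1-bromo-3-methoxybenzene | COc1cc(Br)ccc1OCc1ccccc1
F7 | step 4 | tributyl(4-benzyloxy-3-methoxyphenyl)stannane | CCCC[Sn](CCCC)(CCCC)c1ccc(OCc2ccccc2)c(OC)c1
F8 | step 11 | 2-(4-benzyloxy-3-methoxyphenyl)-5-hydroxy-4-oxo-4H-chromene-3,7-diyl bis(2,2,2-trichloroethyl) bis(sulfate) | COc1cc(-c2oc3cc(OS(=O)(=O)OCC(Cl)(Cl)Cl)cc(O)c3c(=O)c2OS(=O)(=O)OCC(Cl)(Cl)Cl)ccc1OCc1ccccc1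
A1 | alternative 1 | 3,5-bis(methoxymethoxy)-2-(trimethylsilyl)phenyl trifluoromethanesulfonate | COCOc1cc(OCOC)c([Si](C)(C)C)c(OS(=O)(=O)C(F)(F)F)c1
A2 | alternative 1 | (Z)-3-(4-benzyloxy-3-methoxyphenyl)-2-(methoxymethoxy)prop-2-enoic acid | COCO/C(=C\c1ccc(OCc2ccccc2)c(OC)c1)C(=O)O
A3 | alternative 1 | racemic trans-2-(4-benzyloxy-3-methoxyphenyl)-3,5,7-tris(methoxymethoxy)chroman-4-one (one enantiomer drawn) | COc1cc([C@@H]2[C@@H](OCOC)C(=O)c3c(OCOC)cc(OCOC)cc3O2)ccc1OCc1ccccc1
A4 | alternative 2 | 2-(4-methoxybenzyloxy)-1-(2,4,6-trifluorophenyl)ethan-1-one | COc1ccc(COCC(=O)c2c(F)cc(F)cc2F)cc1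
A5 | alternative 2 | 4-benzyloxy-3-methoxybenzoyl chloride | COc1cc(C(=O)Cl)ccc1OCc1ccccc1
A6 | alternative 2 | 2-(4-benzyloxy-3-methoxyphenyl)-5,7-difluoro-3-(4-methoxybenzyloxy)chromen-4-one | COc1ccc(COc2c(-c3ccc(OCc4ccccc4)c(OC)c3)oc3cc(F)cc(F)c3c2=O)cc1
A7 | alternative 3 | phloroglucinol | Oc1cc(O)cc(O)c1
A8 | alternative 3 | racemic ethyl 2-(benzoyloxy)-3-(4-benzyloxy-3-methoxyphenyl)-3-oxopropanoate | CCOC(=O)C(OC(=O)c1ccccc1)C(=O)c1ccc(OCc2ccccc2)c(OC)c1
A9 | alternative 3 | 2-(4-benzyloxy-3-methoxyphenyl)-5,7-dihydroxy-4-oxo-4H-chromen-3-yl benzoate | COc1cc(-c2oc3cc(O)cc(O)c3c(=O)c2OC(=O)c2ccccc2)ccc1OCc1ccccc1
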